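**Retrosynthetic overview**
- The target is 5-formyl-δ-tocotrienol, (R) at C2. The C5 aldehyde is put on last by ortho-formylation of (R)-δ-tocotrienol.
- The pyran ring is closed through O1–C8a: the C2 tertiary hydroxyl is added oxidatively to a 4-methoxyphenol, and the 8a-methoxy ketal is then reduced with loss of methanol. The C2–O bond is never broken.
- C4–C4a comes from opening an (R)-2,2-disubstituted oxetane at its CH2 with an aryllithium made from 2-methylhydroquinone.
- The strategy rests on one feature: C2, with its methyl, O1 and the C1'–C12' trienyl chain, is the carbonyl carbon of farnesylacetone, and C3 and C4 are two CH2 units delivered by a sulfoxonium ylide.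
- Ring order: oxetane (step 1, temporary), then the pyran ring (step 7, aromatised in step 8). The arene is bought.

Key step: step 1

Assumption: the (R)-binaphthoxide catalyst is taken to give the (R) configuration at C2; if the sense of induction for this ketone is the opposite, the (S)-binaphthoxide catalyst is used with no other change.

**Step 1**
Reactants: 1 (5E,9E)-farnesylacetone; 2 trimethylsulfoxonium iodide
Product: 4 (R)-2-methyl-2-[(3E,7E)-4,8,12-trimethyltrideca-3,7,11-trienyl]oxetane, via (R)-epoxide 3 (not isolated)
Conditions: 2, NaH, THF, reflux (ylide solution); 1, LaLi3[(R)-binaphthoxide]3 = LaLi3(O2C20H12)3 (5 mol %), (2,4,6-(MeO)3C6H2)3P=O (5 mol %), 5 Å MS, THF, rt; then more ylide (1.2 equiv) and catalyst (15 mol %), 45 °C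
Reagents that add atoms: dimethylsulfoxonium methylide (made in the flask from 2), C[S+](C)(=O)[CH2-]
Why: The La/Li binaphthoxide–phosphine oxide complex should bind the ketone at a Lewis acidic metal and guide the ylide through a binaphthoxide oxygen, so that CH2 adds to one carbonyl face and the betaine closes by 3-exo-tet displacement of DMSO to epoxide 3 (C2–C3 bond). A second ylide then opens the epoxide at its CH2 by SN2 attack, and the γ-sulfoxonium alkoxide closes by 4-exo-tet displacement of DMSO to the oxetane (C3–C4 bond), with the C2–O bond intact throughout. The closest known reaction type is the catalytic asymmetric Corey–Chaykovsky epoxidation of methyl ketones and its one-pot sequential extension to 2,2-disubstituted oxetanes. The C2 stereocentre is set under catalyst control in the first addition, which distinguishes CH3 from the CH2CH2 chain, and the chiral catalyst should expand the major epoxide enantiomer faster, which raises the enantiomeric purity of 4. The step needs C=O over C=C chemoselectivity and epoxide opening at CH2 only; the nucleophilic ylide has no reason to attack isolated trisubstituted alkenes, and the quaternary epoxide carbon is blocked.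

**Step 2**
Reactants: 5 2-methylhydroquinone
Product: 6 2-methyl-4-(triisopropylsilyloxy)phenol
Conditions: TIPSCl (1.0 equiv), imidazole, DMF, 0 °C
Reagents that add atoms: triisopropylsilyl chloride, CC(C)[Si](Cl)(C(C)C)C(C)C
Why: Silylation with the bulky chlorosilane should take the hydroxyl remote from the methyl group, which is both less hindered and more acidic; the minor regioisomer and bis-silyl ether are removed by chromatography.

**Step 3**
Reactants: 6 2-methyl-4-(triisopropylsilyloxy)phenol
Product: 7 2-bromo-6-methyl-4-(triisopropylsilyloxy)phenol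
Conditions: NBS, iPr2NH (cat.), CH2Cl2, 0 °C
Reagents that add atoms: N-bromosuccinimide, O=C1CCC(=O)N1Br
Why: Amine-catalysed electrophilic ortho-bromination of a free phenol should go to the only open position next to OH, since the para position is blocked and the positions next to the bulky silyl ether are shielded.

**Step 4**
Reactants: 7 2-bromo-6-methyl-4-(triisopropylsilyloxy)phenol
Product: 8 (3-bromo-4-methoxy-5-methylphenoxy)triisopropylsilane
Conditions: MeI, K2CO3, acetone, rt
Reagents that add atoms: iodomethane, CI
Why: Williamson O-methylation of the phenoxide; the aryl triisopropylsilyl ether should survive carbonate in acetone.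

**Step 5**
Reactants: 8 (3-bromo-4-methoxy-5-methylphenoxy)triisopropylsilane; 4 (R)-2-methyl-2-[(3E,7E)-4,8,12-trimethyltrideca-3,7,11-trienyl]oxetane
Product: 10 (3R,6E,10E)-1-[2-methoxy-3-methyl-5-(triisopropylsilyloxy)phenyl]-3,7,11,15-tetramethylhexadeca-6,10,14-trien-3-ol, via aryllithium 9 (not isolated)
Conditions: 8 (2.5 equiv), t-BuLi (5 equiv), Et2O, −78 °C; then 4, BF3·OEt2, THF, −78 °C
Reagents that add atoms: none
Why: Bromine–lithium exchange gives a regiodefined aryllithium (lithium meta to the silyl ether, so no silyl migration), which should open the BF3-activated oxetane by SN2 attack at the unsubstituted CH2 (organolithium/BF3 oxetane opening), forming C4–C4a and leaving the C2–O bond and its configuration untouched.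

**Step 6**
Reactants: 10 the silyl ether from step 5
Product: 11 3-[(3R,6E,10E)-3-hydroxy-3,7,11,15-tetramethylhexadeca-6,10,14-trienyl]-4-methoxy-5-methylphenol
Conditions: Bu4NF, THF, 0 °C; aq. NH4Cl
Reagents that add atoms: none
Why: Fluoride cleavage of the aryl silyl ether; the tertiary alcohol, the methyl ether and the triene are inert to fluoride.

**Step 7**
Reactants: 11 the 4-methoxyphenol from step 6
Product: 12 (2R)-8a-methoxy-2,8-dimethyl-2-[(3E,7E)-4,8,12-trimethyltrideca-3,7,11-trienyl]-3,4-dihydro-2H-chromen-6(8aH)-one (mixture of C8a epimers)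
Conditions: PhI(OAc)2 (1.05 equiv), MeCN, 0 °C
Reagents that add atoms: none
Why: Oxidative dearomatisation of a 4-methoxyphenol by the trivalent-iodine reagent should give an aryloxy-iodane/phenoxenium species that is captured at the methoxy-bearing para carbon C8a by the tethered tertiary hydroxyl in a six-membered closure, forming O1–C8a and the mixed quinone monoketal; the C8a configuration is irrelevant because it is lost on aromatisation.

**Step 8**
Reactants: 12 the 8a-methoxy ketal from step 7
Product: 13 (R)-δ-tocotrienol, (2R)-2,8-dimethyl-2-[(3E,7E)-4,8,12-trimethyltrideca-3,7,11-trienyl]-3,4-dihydro-2H-chromen-6-ol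
Conditions: L-ascorbic acid (excess), AcOH, degassed THF/MeOH, rt
Reagents that add atoms: none
Why: Reductive aromatisation as known for 8a-alkoxy chromenones (tocopherones): acid ionises the ketal reversibly, loss of methanol gives the cyclic chromanoxylium cation, which ascorbate reduces by two electrons to the chromanol, while a ring-opened cation merely recloses; C2–O stays intact.

**Step 9**
Reactants: 13 (R)-δ-tocotrienol
Product: 15 (2R)-6-hydroxy-2,8-dimethyl-2-[(3E,7E)-4,8,12-trimethyltrideca-3,7,11-trienyl]-3,4-dihydro-2H-chromene-5-carbaldehyde (target), via 5-hydroxymethyl chromanol 14 (not isolated)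
Conditions: MgCl2, Et3N, (CH2O)n, THF, reflux, argon
Reagents that add atoms: paraformaldehyde (formaldehyde), C=O
Why: Casnati–Skattebøl ortho-formylation: the magnesium phenoxide is hydroxymethylated ortho to oxygen and the benzylic alkoxide is oxidised by hydride transfer to a second formaldehyde; C5 should be preferred over C7 because of the bond fixation imposed by the fused pyran ring, as in electrophilic substitutions of δ-tocopherol, and the non-acidic medium spares the triene.

**Compound list**
1 | (5E,9E)-farnesylacetone | CC(C)=CCC/C(C)=C/CC/C(C)=C/CCC(C)=O | starting material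
2 | trimethylsulfoxonium iodide | C[S+](C)(C)=O.[I-] | starting material
3 | (R)-2-methyl-2-[(3E,7E)-4,8,12-trimethyltrideca-3,7,11-trienyl]oxirane | CC(C)=CCC/C(C)=C/CC/C(C)=C/CC[C@]1(C)CO1 | intermediate
4 | (R)-2-methyl-2-[(3E,7E)-4,8,12-trimethyltrideca-3,7,11-trienyl]oxetane | CC(C)=CCC/C(C)=C/CC/C(C)=C/CC[C@]1(C)CCO1 | intermediate
5 | 2-methylhydroquinone | Cc1cc(O)ccc1O | starting material
6 | 2-methyl-4-(triisopropylsilyloxy)phenol | Cc1cc(O[Si](C(C)C)(C(C)C)C(C)C)ccc1O | intermediate
7 | 2-bromo-6-methyl-4-(triisopropylsilyloxy)phenol | Cc1cc(O[Si](C(C)C)(C(C)C)C(C)C)cc(Br)c1O | intermediate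
8 | (3-bromo-4-methoxy-5-methylphenoxy)triisopropylsilane | COc1c(C)cc(O[Si](C(C)C)(C(C)C)C(C)C)cc1Br | intermediate
9 | [2-methoxy-3-methyl-5-(triisopropylsilyloxy)phenyl]lithium | [Li]c1cc(O[Si](C(C)C)(C(C)C)C(C)C)cc(C)c1OC | intermediate
10 | (3R,6E,10E)-1-[2-methoxy-3-methyl-5-(triisopropylsilyloxy)phenyl]-3,7,11,15-tetramethylhexadeca-6,10,14-trien-3-ol | CC(C)=CCC/C(C)=C/CC/C(C)=C/CC[C@@](C)(O)CCc1cc(O[Si](C(C)C)(C(C)C)C(C)C)cc(C)c1OC | intermediate
11 | 3-[(3R,6E,10E)-3-hydroxy-3,7,11,15-tetramethylhexadeca-6,10,14-trienyl]-4-methoxy-5-methylphenol | CC(C)=CCC/C(C)=C/CC/C(C)=C/CC[C@@](C)(O)CCc1cc(O)cc(C)c1OC | intermediate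
12 | (2R)-8a-methoxy-2,8-dimethyl-2-[(3E,7E)-4,8,12-trimethyltrideca-3,7,11-trienyl]-3,4-dihydro-2H-chromen-6(8aH)-one, C8a epimers | CC(C)=CCC/C(C)=C/CC/C(C)=C/CC[C@]1(C)CCC2=CC(=O)C=C(C)C2(OC)O1 | intermediate
13 | (R)-δ-tocotrienol | CC(C)=CCC/C(C)=C/CC/C(C)=C/CC[C@]1(C)CCc2cc(O)cc(C)c2O1 | intermediate
14 | (2R)-5-(hydroxymethyl)-2,8-dimethyl-2-[(3E,7E)-4,8,12-trimethyltrideca-3,7,11-trienyl]-3,4-dihydro-2H-chromen-6-ol (as magnesium salt) | CC(C)=CCC/C(C)=C/CC/C(C)=C/CC[C@]1(C)CCc2c(CO)c(O)cc(C)c2O1 | intermediate
15 | (2R)-6-hydroxy-2,8-dimethyl-2-[(3E,7E)-4,8,12-trimethyltrideca-3,7,11-trienyl]-3,4-dihydro-2H-chromene-5-carbaldehyde | CC(C)=CCC/C(C)=C/CC/C(C)=C/CC[C@]1(C)CCc2c(C=O)c(O)cc(C)c2O1 | target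

**Step count**
Total: 9 steps. Longest linear sequence: 8 steps (5 to 15 through steps 2–9); 6 steps from farnesylacetone 1.

**Steps most likely to fail**

Step 7. The oxidised arene may be captured by acetate or adventitious water instead of the hindered tertiary hydroxyl, or the iodane may attack the chain alkenes. Fallback from 11: oxidative demethylation with (NH4)2Ce(NO3)6 in MeCN/H2O at 0 °C should give the hydroxyalkyl benzoquinone F2. Equilibration of F2 in MeOH/HC(OMe)3 with catalytic pyridinium tosylate should then add the tertiary hydroxyl to the neighbouring carbonyl and methylate the hemiketal, as known for tocopherylquinones. This forms the same O1–C8a bond under thermodynamic control and rejoins the route at 12.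

Step 8. The ketal may hydrolyse to the quinone faster than it is reduced, or aromatise with loss of the ring oxygen instead of methoxide. Fallback from 12: 1,2-reduction of the dienone with NaBH4/CeCl3·7H2O in MeOH at −78 °C should give the dienol F3, so that no quinone-level species meets acid and water. Brief treatment of F3 with pyridinium tosylate or silica gel in CH2Cl2 should ionise C8a with loss of methanol and of the C6 proton, rejoining the route at 13. Any material that aromatises with ring opening is phenol 11 and is returned to step 7.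

Step 5. BF3 may ionise the tertiary C2–O bond of the oxetane, leading to elimination or cation–olefin cyclisation, or may consume the aryllithium as a borate. Fallback from 8: magnesium insertion (Mg, THF) should give the arylmagnesium bromide F1. Copper-catalysed opening of 4 (copper iodide CuI, 10 mol %, THF, rt to 50 °C) is then an SN2 attack at CH2 with no strong Lewis acid present, and rejoins the route at 10.

**Further compounds**
F1 | step 5 | [2-methoxy-3-methyl-5-(triisopropylsilyloxy)phenyl]magnesium bromide | Br[Mg]c1cc(O[Si](C(C)C)(C(C)C)C(C)C)cc(C)c1OC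
F2 | step 7 | 2-[(3R,6E,10E)-3-hydroxy-3,7,11,15-tetramethylhexadeca-6,10,14-trienyl]-6-methyl-1,4-benzoquinone | CC(C)=CCC/C(C)=C/CC/C(C)=C/CC[C@@](C)(O)CCC1=CC(=O)C=C(C)C1=O
F3 | step 8 | (2R)-8a-methoxy-2,8-dimethyl-2-[(3E,7E)-4,8,12-trimethyltrideca-3,7,11-trienyl]-3,4,6,8a-tetrahydro-2H-chromen-6-ol | CC(C)=CCC/C(C)=C/CC/C(C)=C/CC[C@]1(C)CCC2=CC(O)C=C(C)C2(OC)O1
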